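**Numbering used throughout**

1 1,3,5-tris(benzyloxy)benzene · 2 its 2,4-dibromide · 3 1,3,5-tris(benzyloxy)-2,4-dimethoxybenzene · 4 N,2-dimethoxy-N-methylacetamide · 5 aryllithium from 3 · 6 tris(benzyloxy) α-methoxy ketone · 7 mono-debenzylated hydroxy ketone · 8 carbon disulfide · 9 4-hydroxychromene-2-thione · 10 2-(methylsulfanyl)chromone · 11 2-(methanesulfonyl)chromone · 12 2-methoxychromone · 13 silylaryl triflate · 14 4,5-dimethoxybenzyne · 15 2,4,5-trimethoxyphenyl anion · 16 C2 adduct enolate · 17 5,7-bis(benzyloxy)flavone · 18 target

## Analysis of the target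

The target 18 is a flavone: a benzo ring A fused to a 4-pyranone ring C, with an aryl ring B on C2. It has no stereocentre and no stereogenic double bond, so the problem is one of connectivity and oxygen pattern only. Ring A is fully substituted, with C5 to C8 carrying OH, OMe, OH, OMe in turn; ring C carries a methoxy at C3; ring B carries methoxys at C2', C4' and C5' and hydrogens only at C3' and C6'. The sensitive groups are the two free phenols (5-OH chelated to the C4 carbonyl, 7-OH acidic), which sit on an electron-rich, easily oxidised ring and must be told apart from six methyl ethers. They therefore travel as ethers that can be removed without touching an O–methyl bond. The hard points are the alternating OH/OMe pattern on a benzene ring with no free position, and the C2–C1' bond, which joins two electron-rich rings and is flanked by the 3-methoxy and the 2'-methoxy. The strategy rests on ring B: C1' bears C2 of the chromone, the neighbouring C2' bears a methoxy, and the 4'- and 5'-methoxys lie symmetrically about the C1'–C2' bond. C1' and C2' are therefore the two carbons of the symmetric 4,5-dimethoxybenzyne 14, with a carbon and a methoxy group added across it. The counterpart on ring C is that C2 is an acyl-type carbon, so a C2–OMe bond there can be broken by addition and elimination, as an insertion requires.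

## Retrosynthetic reasoning

**18 ⇒ 17.** The two O–H bonds at C5 and C7 are traced back to O–benzyl bonds. This keeps the two phenols distinct from the six methyl ethers to the end and leaves a final hydrogenolysis that cannot touch O–methyl bonds or the pyranone.

**17 ⇒ 12 + 13 (through 14, 15, 16).** The C2–C1' bond and the C2'–OMe bond are cut together, which returns the 2-methoxychromone 12 and the symmetric aryne 14, released from the purchased triflate 13. Cutting here, and not at a ring C closure, means ring B arrives whole in one operation, with its 2'-methoxy placed by the same event that makes the C–C bond. Because 14 is symmetric there is no regiochemistry to control on the aryne. The forward reaction must release 14 slowly, let the alkoxide set free from C2 add to it, and let the resulting anion 15 attack C2 of 12. The adduct 16 then ejects its C2 methoxy group and so carries the chain.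

**12 ⇒ 11 ⇒ 10 ⇒ 9.** The C2–OMe bond is traced back to a C2–S bond. A 2-alkoxychromone cannot be made cleanly by O-alkylation of the oxygen analogue, which is ambident. The sulfur of 9 is alkylated without ambiguity and locks the chromone form in 10. Oxidation to the sulfone 11 then gives a leaving group that an alkoxide displaces at C2 by addition and elimination.

**9 ⇒ 7 + 8.** The C2–C3 and C2–O1 bonds are cut, so C2 comes from carbon disulfide 8. The α-methoxy ketone 7 already holds the 3-methoxy, so ring C is closed with every oxygen in its final place.

**7 ⇒ 6.** One O–benzyl bond ortho to the ketone is cut to free the oxygen that becomes O1. Compound 6 is symmetric, so either ortho benzyl ether gives the same 7, and chelation to the carbonyl singles these two out from the third.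

**6 ⇒ 3 + 4 (through 5).** The aryl–carbonyl bond is cut to the aryllithium 5, made at the only ring C–H of 3, and the Weinreb amide 4. An acylation run with a Lewis acid was set aside: α-alkoxyacylium ions tend to decarbonylate and Lewis acids strip benzyl ethers without control. The anionic route has neither problem.

**3 ⇒ 2 ⇒ 1.** The two C–OMe bonds are traced to C–Br and then to C–H. All three ring positions of 1 are equivalent, so stoichiometry alone decides that two are oxygenated and one is left for the acyl group.

## Alternatives that were turned down

**Alternative 1:** The same C2–C1' bond is cut, but closed with palladium. The bromide A2 carries C2–Br and, on O3, an O–CH2–O tether to a 3,4-dimethoxyphenyl ring. Zerovalent palladium inserts into C2–Br and arylates the ortho C–H of the tethered ring, closing a temporary 1,3-dioxepine to give A1.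
- For: the bond is made intramolecularly, which helps a crowded biaryl-type coupling; direct arylation is an established reaction class; the two bridging oxygens are already the 3- and 2'-oxygens.
- Against: the closure is seven-membered and must pass through an eight-membered palladacycle. The tethered ring has two ortho C–H bonds, and only sterics favour the right one. After the key step the acetal must be cleaved and both freed hydroxyls methylated, and acid strong enough for the acetal would probably also take off the 5-O-benzyl group. The 3-oxygen must stay free until the tether is attached, so the α-methoxy ketone 7 cannot be used, and a 2-bromo-3-hydroxychromone is needed.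
- Comparison: this alternative is stronger in that its bond-forming step has close precedent. The chosen route instead makes the C–C bond and the C2'–OMe bond in one step, carries the 3-methoxy from 4, and needs one step after the key step against about four.

**Alternative 2:** The C4–C4a bond is cut. The acid A4, an (E)-3-aryloxy-2-methoxyacrylic acid, is activated as a mixed anhydride and acylates the only C–H of ring A, closing ring C. The peri 5-O-benzyl group should be lost in the acidic medium, giving A3.
- For: the site of attack is the single free position of a very nucleophilic ring, the closure is six-membered, and acylation of electron-rich arenes is dependable. On regiochemical certainty of the ring closure it is at least as good as the chosen route.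
- Against: the difficulty moves into A4. It is a tetrasubstituted enol ether whose carboxyl must sit cis to the aryloxy group, and simple addition of a phenol to an alkynoate cannot deliver the 2-methoxy substituent. Its aryloxy part needs a phenol with five ring oxygens in three different states, so the symmetry of 1 is lost earlier. Strong acid acts on an enol ether and two benzyl ethers at once.
- Comparison: the chosen route reaches its key precursor 12 by routine steps on a symmetric ring A and uses a purchased ring B partner 13, where this alternative needs a separately built, geometry-defined acrylate.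

**Alternative 3:** The C4a–C4 and C4–C3 bonds are cut. Zerovalent palladium inserts into the C–I bond of the ring A iodide A6 and takes up a carbonyl carbon from the gas phase. The aroylpalladium is captured by the enolate of the ring B ketone A7 to give the diketone A5, with no ring closed.
- For: it is convergent, A6 is one step from 3, A7 is simple, and A5 is the classical flavone precursor, so the end-game is known. On paper it is shorter than the chosen route, and on step economy it is the stronger plan.
- Against: oxidative addition into an iodide with two ortho benzyloxy groups on a penta-oxygenated ring should be slow and protodeiodination competes. The hindered aroylpalladium may be taken by the enolate oxygen instead of carbon. A 2-alkoxy-1,3-diketone is prone to retro-Claisen cleavage under the basic conditions. After the key step a selective mono-debenzylation and a cyclodehydration still have to be done on a late intermediate.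
- Comparison: the chosen route puts its risk on a substrate whose rings A and C are finished, needs no metal, leaves only hydrogenolysis afterwards, and on failure returns unchanged 12 or falls back to 7.

Key step: step 9

## Route

Assumption: 1, 4, 8 and 13 are bought; 9 is drawn as its 4-hydroxy-2-thione tautomer, which equilibrates with the 2-sulfanyl-4-one form and gives the same S-methyl compound.

Step 1
Reactants: 1 1,3,5-tris(benzyloxy)benzene
Product: 2 1,3,5-tris(benzyloxy)-2,4-dibromobenzene
Conditions: NBS (2.05 equiv), CH2Cl2, −10 → 0 °C, dark
Reagents that add atoms: N-bromosuccinimide, O=C1CCC(=O)N1Br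
Why: Electrophilic aromatic bromination; every ring C–H lies between two alkoxy groups and is strongly activated, and because each bromine slows the next substitution, two equivalents should stop at the dibromide.

Step 2
Reactants: 2 1,3,5-tris(benzyloxy)-2,4-dibromobenzene
Product: 3 1,3,5-tris(benzyloxy)-2,4-dimethoxybenzene
Conditions: NaOMe (8 equiv), CuBr (0.3 equiv), DMF/MeOH, 110 °C
Reagents that add atoms: sodium methoxide, C[O-].[Na+]
Why: Ullmann-type methoxylation of aryl bromides mediated by CuBr, a monovalent copper salt; aryl benzyl ethers are inert to methoxide, and both bromides react in the same way.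

Step 3
Reactants: 3 1,3,5-tris(benzyloxy)-2,4-dimethoxybenzene; 4 N,2-dimethoxy-N-methylacetamide
Product: 6 2-methoxy-1-[2,4,6-tris(benzyloxy)-3,5-dimethoxyphenyl]ethan-1-one, via aryllithium 5 (not isolated)
Conditions: n-BuLi, TMEDA, THF, −20 → 0 °C; then 4, −78 → 0 °C; aq. NH4Cl
Reagents that add atoms: none
Why: Directed ortho-metalation at the only ring C–H, which is flanked by two alkoxy groups, followed by Weinreb ketone synthesis; the chelated tetrahedral adduct prevents a second addition, and without a Lewis acid the benzyl ethers should stay in place.

Step 4
Reactants: 6 2-methoxy-1-[2,4,6-tris(benzyloxy)-3,5-dimethoxyphenyl]ethan-1-one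
Product: 7 1-[2,4-bis(benzyloxy)-6-hydroxy-3,5-dimethoxyphenyl]-2-methoxyethan-1-one
Conditions: MgBr2·OEt2 (2 equiv), toluene/Et2O, 70 °C; then 1 M HCl
Reagents that add atoms: none
Why: Chelation-controlled cleavage of a benzyl ether ortho to a carbonyl group; the two ortho ethers are equivalent by symmetry, and once one is cleaved the magnesium phenoxide holds the carbonyl, so the second ortho ether and the remote 4-benzyloxy group should survive.

Step 5
Reactants: 7 1-[2,4-bis(benzyloxy)-6-hydroxy-3,5-dimethoxyphenyl]-2-methoxyethan-1-one; 8 carbon disulfide
Product: 9 5,7-bis(benzyloxy)-4-hydroxy-3,6,8-trimethoxy-2H-chromene-2-thione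
Conditions: KOtBu (3.5 equiv), 8 (1.5 equiv), THF, 0 °C → rt; then 1 M HCl
Reagents that add atoms: none
Why: Claisen-type thioacylation of the ketone enolate by carbon disulfide, then on acidification ring closure of the phenol onto the dithioacid carbon with loss of H2S; this is the established annulation of 2'-hydroxyaryl ketones to 4-hydroxychromene-2-thiones.

Step 6
Reactants: 9 5,7-bis(benzyloxy)-4-hydroxy-3,6,8-trimethoxy-2H-chromene-2-thione
Product: 10 5,7-bis(benzyloxy)-3,6,8-trimethoxy-2-(methylsulfanyl)-4H-chromen-4-one
Conditions: MeI (1.1 equiv), K2CO3, acetone, rt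
Reagents that add atoms: iodomethane, CI
Why: S-alkylation of the ambident thiolate; the soft sulfur reacts with the soft electrophile, which fixes the 4-pyranone tautomer.

Step 7
Reactants: 10 5,7-bis(benzyloxy)-3,6,8-trimethoxy-2-(methylsulfanyl)-4H-chromen-4-one
Product: 11 5,7-bis(benzyloxy)-2-(methanesulfonyl)-3,6,8-trimethoxy-4H-chromen-4-one
Conditions: mCPBA (2.3 equiv), CH2Cl2, 0 °C → rt
Reagents that add atoms: meta-chloroperbenzoic acid, O=C(OO)c1cccc(Cl)c1
Why: Peracid oxidation of a sulfide to the sulfone; sulfur is oxidised far faster than the C2=C3 bond, which belongs to a vinylogous ester and is a poor epoxidation substrate.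

Step 8
Reactants: 11 5,7-bis(benzyloxy)-2-(methanesulfonyl)-3,6,8-trimethoxy-4H-chromen-4-one
Product: 12 5,7-bis(benzyloxy)-2,3,6,8-tetramethoxy-4H-chromen-4-one
Conditions: NaOMe (1.05 equiv, minimal MeOH), THF, −20 → 0 °C; AcOH quench
Reagents that add atoms: sodium methoxide, C[O-].[Na+]
Why: Nucleophilic vinylic substitution by addition and elimination at C2 of a 2-sulfonylchromone, with methanesulfinate leaving; one equivalent of alkoxide in a largely aprotic medium limits further addition to the product.

Step 9
Reactants: 12 5,7-bis(benzyloxy)-2,3,6,8-tetramethoxy-4H-chromen-4-one; 13 4,5-dimethoxy-2-(trimethylsilyl)phenyl trifluoromethanesulfonate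
Product: 17 5,7-bis(benzyloxy)-3,6,8-trimethoxy-2-(2,4,5-trimethoxyphenyl)-4H-chromen-4-one, via 4,5-dimethoxybenzyne 14 (not isolated), via 2,4,5-trimethoxyphenyl anion 15 (not isolated), via C2 adduct enolate 16 (not isolated)
Conditions: CsF (3 equiv), 18-crown-6 (0.5 equiv), NaOMe (0.1 equiv), THF, 40 °C; 13 (1.5 equiv) added over 6 h
Reagents that add atoms: none
Why: Proposed new method: fluoride removes the silyl group of 13 and triflate leaves, giving the symmetric aryne 14; methoxide (first from the catalytic NaOMe, then from the chromone) adds to one of its two equivalent carbons to give the ortho-methoxy aryl anion 15, which attacks C2 of 12, the carbon of a vinylogous carbonate, to give the enolate 16; 16 restores the pyranone by expelling methoxide, which carries the chain, so the net result is insertion of the aryne into the C2–OMe bond with formation of C2–C1' and C2'–OMe. The closest known reaction types are aryne insertions into the carbon–heteroatom sigma bonds of acyl chlorides, amides and thioesters, and three-component aryne couplings in which an anionic nucleophile and a carbon electrophile add across the triple bond; insertion into the C–O bond of a 2-alkoxychromone is not known. No ring is closed and no stereocentre remains, because C2 is tetrahedral only in 16. Regiochemistry on the aryne does not arise, since the two carbons of the triple bond of 14 are related by symmetry and either direction of addition gives the 2',4',5' pattern. The step needs attack at C2 and not at C4: C4 is flanked by the 5-benzyloxy and 3-methoxy groups and is a weakly electrophilic vinylogous carbonate carbonyl, whereas C2 carries a leaving group, and attack of methoxide itself at C2 only returns 12. It also needs 15 to meet 12 before a proton or a second aryne does: THF replaces the more acidic MeCN, slow addition of 13 keeps 12 in excess over 14 at all times, and the sparingly soluble CsF releases 14 gradually.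

Step 10
Reactants: 17 5,7-bis(benzyloxy)-3,6,8-trimethoxy-2-(2,4,5-trimethoxyphenyl)-4H-chromen-4-one
Product: 18 5,7-dihydroxy-3,6,8-trimethoxy-2-(2,4,5-trimethoxyphenyl)-4H-chromen-4-one
Conditions: H2 (1 atm), 10% Pd/C, EtOAc/MeOH, rt
Reagents that add atoms: none
Why: Hydrogenolysis of aryl benzyl ethers over palladium on carbon; methyl ethers are untouched and the tetrasubstituted, conjugated C2=C3 bond of a flavone is not reduced under these mild conditions.

## Compound list

1 | 1,3,5-tris(benzyloxy)benzene | c1ccc(COc2cc(OCc3ccccc3)cc(OCc3ccccc3)c2)cc1 | starting material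
2 | 1,3,5-tris(benzyloxy)-2,4-dibromobenzene | Brc1c(OCc2ccccc2)cc(OCc2ccccc2)c(Br)c1OCc1ccccc1 | intermediate
3 | 1,3,5-tris(benzyloxy)-2,4-dimethoxybenzene | COc1c(OCc2ccccc2)cc(OCc2ccccc2)c(OC)c1OCc1ccccc1 | intermediate
4 | N,2-dimethoxy-N-methylacetamide | COCC(=O)N(C)OC | starting material
5 | [2,4,6-tris(benzyloxy)-3,5-dimethoxyphenyl]lithium | [Li]c1c(OCc2ccccc2)c(OC)c(OCc2ccccc2)c(OC)c1OCc1ccccc1 | intermediate
6 | 2-methoxy-1-[2,4,6-tris(benzyloxy)-3,5-dimethoxyphenyl]ethan-1-one | COCC(=O)c1c(OCc2ccccc2)c(OC)c(OCc2ccccc2)c(OC)c1OCc1ccccc1 | intermediate
7 | 1-[2,4-bis(benzyloxy)-6-hydroxy-3,5-dimethoxyphenyl]-2-methoxyethan-1-one | COCC(=O)c1c(O)c(OC)c(OCc2ccccc2)c(OC)c1OCc1ccccc1 | intermediate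
8 | carbon disulfide | S=C=S | starting material
9 | 5,7-bis(benzyloxy)-4-hydroxy-3,6,8-trimethoxy-2H-chromene-2-thione | COc1c(O)c2c(OCc3ccccc3)c(OC)c(OCc3ccccc3)c(OC)c2oc1=S | intermediate
10 | 5,7-bis(benzyloxy)-3,6,8-trimethoxy-2-(methylsulfanyl)-4H-chromen-4-one | CSc1oc2c(OC)c(OCc3ccccc3)c(OC)c(OCc3ccccc3)c2c(=O)c1OC | intermediate
11 | 5,7-bis(benzyloxy)-2-(methanesulfonyl)-3,6,8-trimethoxy-4H-chromen-4-one | CS(=O)(=O)c1oc2c(OC)c(OCc3ccccc3)c(OC)c(OCc3ccccc3)c2c(=O)c1OC | intermediate
12 | 5,7-bis(benzyloxy)-2,3,6,8-tetramethoxy-4H-chromen-4-one | COc1oc2c(OC)c(OCc3ccccc3)c(OC)c(OCc3ccccc3)c2c(=O)c1OC | intermediate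
13 | 4,5-dimethoxy-2-(trimethylsilyl)phenyl trifluoromethanesulfonate | COc1cc(OS(=O)(=O)C(F)(F)F)c([Si](C)(C)C)cc1OC | starting material
14 | 4,5-dimethoxybenzyne (1,2-didehydro-4,5-dimethoxybenzene) | COC1=CC#CC=C1OC | intermediate
15 | 2,4,5-trimethoxyphenyl anion, caesium salt | COc1cc(OC)c(OC)c[c-]1.[Cs+] | intermediate
16 | caesium 5,7-bis(benzyloxy)-2,3,6,8-tetramethoxy-2-(2,4,5-trimethoxyphenyl)-2H-chromen-4-olate (racemic at C2, transient) | COc1cc(OC)c(C2(OC)Oc3c(OC)c(OCc4ccccc4)c(OC)c(OCc4ccccc4)c3C([O-])=C2OC)cc1OC.[Cs+] | intermediate
17 | 5,7-bis(benzyloxy)-3,6,8-trimethoxy-2-(2,4,5-trimethoxyphenyl)-4H-chromen-4-one | COc1cc(OC)c(-c2oc3c(OC)c(OCc4ccccc4)c(OC)c(OCc4ccccc4)c3c(=O)c2OC)cc1OC | intermediate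
18 | 5,7-dihydroxy-3,6,8-trimethoxy-2-(2,4,5-trimethoxyphenyl)-4H-chromen-4-one (5,7-dihydroxy-3,6,8,2',4',5'-hexamethoxyflavone) | COc1cc(OC)c(-c2oc3c(OC)c(O)c(OC)c(O)c3c(=O)c2OC)cc1OC | target

## Step count and least certain steps

Total step count: 10. Longest linear sequence: 10 steps (1 → 18); 4, 8 and 13 enter as purchased compounds.

**Step 9 (key step).** The aryl anion 15 may be lost before it reaches C2 of 12, by protonation (moisture, benzylic C–H) or by addition to a second molecule of 14, either of which drains the methoxide chain. The aryne may also add across the electron-rich C2=C3 bond of 12 in a [2+2] sense, or 15 may add at C4. Fallback by known chemistry, setting out from 7 and returning at 17: O-acylation of 7 with 2,4,5-trimethoxybenzoyl chloride (pyridine, DMAP) should give the ester 3,5-bis(benzyloxy)-2,4-dimethoxy-6-(methoxyacetyl)phenyl 2,4,5-trimethoxybenzoate F1. Baker–Venkataraman rearrangement (LiN(SiMe3)2, THF, −78 → 0 °C) should give the diketone 1-[2,4-bis(benzyloxy)-6-hydroxy-3,5-dimethoxyphenyl]-2-methoxy-3-(2,4,5-trimethoxyphenyl)propane-1,3-dione F2. Cyclodehydration (cat. TsOH, toluene, 80 °C) should then give 17, which goes on to step 10. This classical sequence is no longer than steps 5 to 9.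

**Step 2.** Hydrodebromination at one or both crowded positions may compete with C–O coupling and leave under-oxygenated material. Fallback from 2, returning at 3: Pd-catalysed hydroxylation (Pd2(dba)3, tBuXPhos, KOH, dioxane/H2O, 100 °C) should give 2,4,6-tris(benzyloxy)benzene-1,3-diol F3. This is methylated at once under inert gas (MeI, K2CO3, DMF) to give 3.

**Step 3.** Deprotonation may occur at a benzylic O–CH2 group instead of the ring C–H and lead to [1,2]-Wittig rearrangement, or the hindered aryllithium may enolise 4 and return 3. Fallback from 3, returning at 7: Friedel–Crafts acylation with methoxyacetyl chloride and AlCl3 in Et2O at 0 °C, in which the aluminium chelate of the new ketone should cleave one ortho benzyl ether in the same flask. This fallback makes no new compound (F0) and replaces steps 3 and 4. It is not the first choice because the acylium ion can decarbonylate and the Lewis acid can remove further benzyl groups.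

**Step 4.** Debenzylation may not stop after one group, since the second ortho ether and the 4-benzyloxy group each have a neighbouring Lewis-basic oxygen. Fallback from 6, returning at 7: hydrogenolysis of all three benzyl ethers (H2, Pd/C) should give 2-methoxy-1-(2,4,6-trihydroxy-3,5-dimethoxyphenyl)ethan-1-one F4. Twofold benzylation (BnBr 2 equiv, K2CO3, acetone) should spare the hydroxyl that is hydrogen-bonded to the carbonyl and give 7.

**Step 8.** Methanol or methoxide may add a second time at C2 of 12, giving an ortho ester and then opening the pyranone. Fallback from 7, returning at 12 and replacing steps 5 to 8: Claisen condensation and lactonisation with dimethyl carbonate and NaH (toluene, reflux) should give 5,7-bis(benzyloxy)-4-hydroxy-3,6,8-trimethoxy-2H-chromen-2-one F5. O-methylation with (trimethylsilyl)diazomethane should give 12 together with its 4-methoxycoumarin isomer, which must be separated; the 5-benzyloxy group beside O4 should bias methylation towards the ring-carbonyl oxygen.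

## Further compounds

F1 | step 9 | 3,5-bis(benzyloxy)-2,4-dimethoxy-6-(methoxyacetyl)phenyl 2,4,5-trimethoxybenzoate | COCC(=O)c1c(OC(=O)c2cc(OC)c(OC)cc2OC)c(OC)c(OCc2ccccc2)c(OC)c1OCc1ccccc1
F2 | step 9 | 1-[2,4-bis(benzyloxy)-6-hydroxy-3,5-dimethoxyphenyl]-2-methoxy-3-(2,4,5-trimethoxyphenyl)propane-1,3-dione (racemic, enolisable) | COC(C(=O)c1cc(OC)c(OC)cc1OC)C(=O)c1c(O)c(OC)c(OCc2ccccc2)c(OC)c1OCc1ccccc1
F3 | step 2 | 2,4,6-tris(benzyloxy)benzene-1,3-diol | Oc1c(OCc2ccccc2)cc(OCc2ccccc2)c(O)c1OCc1ccccc1
F0 | step 3 | none | none
F4 | step 4 | 2-methoxy-1-(2,4,6-trihydroxy-3,5-dimethoxyphenyl)ethan-1-one | COCC(=O)c1c(O)c(OC)c(O)c(OC)c1O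
F5 | step 8 | 5,7-bis(benzyloxy)-4-hydroxy-3,6,8-trimethoxy-2H-chromen-2-one | COc1c(O)c2c(OCc3ccccc3)c(OC)c(OCc3ccccc3)c(OC)c2oc1=O
A1 | alternative 1 | methylene-bridged flavone with O3 and O2' joined as a fused 1,3-dioxepine, 5,7-dibenzyl ether | COc1cc2c(cc1OC)-c1oc3c(OC)c(OCc4ccccc4)c(OC)c(OCc4ccccc4)c3c(=O)c1OCO2
A2 | alternative 1 | 5,7-bis(benzyloxy)-2-bromo-3-[(3,4-dimethoxyphenoxy)methoxy]-6,8-dimethoxy-4H-chromen-4-one | COc1ccc(OCOc2c(Br)oc3c(OC)c(OCc4ccccc4)c(OC)c(OCc4ccccc4)c3c2=O)cc1OC
A3 | alternative 2 | 7-(benzyloxy)-5-hydroxy-3,6,8-trimethoxy-2-(2,4,5-trimethoxyphenyl)-4H-chromen-4-one | COc1cc(OC)c(-c2oc3c(OC)c(OCc4ccccc4)c(OC)c(O)c3c(=O)c2OC)cc1OC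
A4 | alternative 2 | (E)-3-[3,5-bis(benzyloxy)-2,4-dimethoxyphenoxy]-2-methoxy-3-(2,4,5-trimethoxyphenyl)prop-2-enoic acid | CO/C(C(=O)O)=C(/Oc1cc(OCc2ccccc2)c(OC)c(OCc2ccccc2)c1OC)c1cc(OC)c(OC)cc1OC
A5 | alternative 3 | 2-methoxy-1-[2,4,6-tris(benzyloxy)-3,5-dimethoxyphenyl]-3-(2,4,5-trimethoxyphenyl)propane-1,3-dione (racemic, enolisable) | COC(C(=O)c1c(OCc2ccccc2)c(OC)c(OCc2ccccc2)c(OC)c1OCc1ccccc1)C(=O)c1cc(OC)c(OC)cc1OC
A6 | alternative 3 | 1,3,5-tris(benzyloxy)-2-iodo-4,6-dimethoxybenzene | COc1c(OCc2ccccc2)c(I)c(OCc2ccccc2)c(OC)c1OCc1ccccc1
A7 | alternative 3 | 2-methoxy-1-(2,4,5-trimethoxyphenyl)ethan-1-one | COCC(=O)c1cc(OC)c(OC)cc1OC
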